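**Plan**
- Retrosynthesis: the three O–S bonds (O3, O5, O4') and the benzyl mask on O3' are removed first. The C3–O bond is cut next, which leads back to a flavone whose ring C is cut at O1–C8a, C4–C4a and O1–C2.
- Enabling feature: in ring A, O5 sits on C5, the direct neighbour of C4a, so a C4a≡C8a triple bond is that of a 3-alkoxyaryne. Its polarisation admits an oxygen nucleophile only at C8a and leaves C4a for the acyl carbon, which fixes the 5,7-pattern.
- Forward: ring A is bought and armed as an ortho-silylaryl triflate (steps 1–3). Ring B is bought and extended to an arylpropiolic acid (steps 4–7). Ring C forms in step 8 when the two are joined.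
- Endgame: C3 is hydroxylated, the two MOM groups (O5, O4') are removed, the three free hydroxyls are sulfated and O3' is debenzylated. O7 keeps its methyl group throughout.
- Stereochemistry: the target has no stereocentre and no stereogenic double bond, so nothing has to be controlled.

Key step: step 8

Assumption: the target is drawn as the free tris(hydrogen sulfate). Aryl hydrogen sulfates hydrolyse under their own acidity, so the material is carried and stored as the triethylammonium salt. The acid form is released only in the last operation, by cold cation exchange.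

**Step 1**
Reactants: 1 5-methoxyresorcinol
Product: 2 2-iodo-5-methoxybenzene-1,3-diol
Conditions: I2 (1.0 equiv), NaHCO3 (1.1 equiv), H2O, 0 °C to rt
Reagents that add atoms: iodine, II
Why: Electrophilic aromatic iodination of the phenoxide under bicarbonate buffering is kinetically directed to the carbon flanked by both hydroxyls, as in the standard preparation of 2-iodoresorcinol, and the absence of acid prevents migration of iodine to C4.

**Step 2**
Reactants: 2 2-iodo-5-methoxybenzene-1,3-diol
Product: 3 2-iodo-5-methoxy-3-(methoxymethoxy)phenol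
Conditions: MOMCl (1.0 equiv), K2CO3 (1.0 equiv), acetone, 0 °C to rt
Reagents that add atoms: chloromethyl methyl ether, COCCl
Why: Williamson-type O-alkylation with one equivalent of MOMCl differentiates the two equivalent phenols statistically, which is acceptable this early because recovered 2 is recycled.

**Step 3**
Reactants: 3 2-iodo-5-methoxy-3-(methoxymethoxy)phenol
Product: 6 5-methoxy-3-(methoxymethoxy)-2-(trimethylsilyl)phenyl trifluoromethanesulfonate, via aryl trimethylsilyl ether 4 (not isolated), via lithium silylphenoxide 5 (not isolated)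
Conditions: HMDS, THF, 70 °C, then evaporate; n-BuLi (1.1 equiv), THF, −78 °C to −20 °C; Tf2O, −78 °C
Reagents that add atoms: hexamethyldisilazane, C[Si](C)(C)N[Si](C)(C)C; trifluoromethanesulfonic anhydride, O=S(=O)(OS(=O)(=O)C(F)(F)F)C(F)(F)F; n-butyllithium, [Li]CCCC (lithium of 5 only)
Why: O-silylation, iodine–lithium exchange and retro-Brook (1,3 O-to-C) silyl migration put silicon exactly where iodine stood, and the released lithium phenoxide is triflated in situ, which is the standard route from ortho-halophenols to ortho-silylaryl triflates.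

**Step 4**
Reactants: 7 3,4-dihydroxybenzaldehyde
Product: 8 3-hydroxy-4-(methoxymethoxy)benzaldehyde
Conditions: MOMCl (1.05 equiv), K2CO3 (1.1 equiv), acetone, 0 °C to rt
Reagents that add atoms: chloromethyl methyl ether, COCCl
Why: The 4-OH, para to the formyl group, is the more acidic phenol, so a weak base ionises it alone and the Williamson-type alkylation is regioselective, as is well known for 4-O-protection of this aldehyde.

**Step 5**
Reactants: 8 3-hydroxy-4-(methoxymethoxy)benzaldehyde
Product: 9 3-(benzyloxy)-4-(methoxymethoxy)benzaldehyde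
Conditions: BnBr, K2CO3, DMF, rt
Reagents that add atoms: benzyl bromide, BrCc1ccccc1
Why: Williamson ether synthesis on the only remaining phenol places on O3' the one group that will outlast acid and sulfation.

**Step 6**
Reactants: 9 3-(benzyloxy)-4-(methoxymethoxy)benzaldehyde
Product: 10 2-(benzyloxy)-4-(2,2-dibromoethenyl)-1-(methoxymethoxy)benzene
Conditions: CBr4, PPh3, Et3N, CH2Cl2, 0 °C
Reagents that add atoms: carbon tetrabromide, BrC(Br)(Br)Br
Why: This is the first stage of the Corey–Fuchs homologation (Wittig-type dibromoolefination), buffered with Et3N so that the MOM acetal never meets HBr.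

**Step 7**
Reactants: 10 2-(benzyloxy)-4-(2,2-dibromoethenyl)-1-(methoxymethoxy)benzene
Product: 12 3-[3-(benzyloxy)-4-(methoxymethoxy)phenyl]prop-2-ynoic acid, via lithium acetylide 11 (not isolated)
Conditions: n-BuLi (2.2 equiv), THF, −78 °C; CO2 (g), −78 °C to rt; cold 1 M HCl to pH 2, immediate extraction
Reagents that add atoms: carbon dioxide, O=C=O; n-butyllithium, [Li]CCCC (lithium of 11 only)
Why: In the second stage of the Corey–Fuchs sequence, bromine–lithium exchange, elimination and deprotonation give the lithium acetylide, whose carboxylation gives the propiolic acid directly, and the brief cold acidification spares the MOM ether.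

**Step 8**
Reactants: 6 5-methoxy-3-(methoxymethoxy)-2-(trimethylsilyl)phenyl trifluoromethanesulfonate (1.5 equiv); 12 3-[3-(benzyloxy)-4-(methoxymethoxy)phenyl]prop-2-ynoic acid
Product: 15 3'-benzyloxy-7-methoxy-5,4'-bis(methoxymethoxy)flavone, via 3-alkoxyaryne 13 (not isolated), via ortho-hydroxyaryl ynone 14 (not isolated)
Conditions: CsF (4 equiv, dried), THF (0.02 M), 125 °C, sealed vessel
Reagents that add atoms: none
Why: CsF removes the silyl group and expels triflate to give aryne 13, whose C4a≡C8a bond is distorted and polarised by the oxygen on C5, so the caesium carboxylate of 12 bonds through oxygen to the remote carbon C8a while the charge develops at C4a beside the inductively withdrawing OMOM group. This aryl anion adds to the neighbouring ester carbonyl to form a four-membered alkoxide that reopens with C–O cleavage, an anionic ortho-Fries-type 1,3-acyl shift that amounts to insertion of the aryne into the acyl–oxygen bond and gives the phenoxide of ynone 14 (O1–C8a and C4–C4a made). The phenoxide closes ring C by 6-endo-dig oxa-Michael addition to the ynone (O1–C2), and the resulting allenolate takes back the proton that had been held on fluoride. The closest known reaction type is the fluoride-induced insertion of arynes into the C–O bond of carboxylic acids to give ortho-hydroxyaryl ketones, which with arylpropiolic acids runs on to flavones. Three selectivities are needed: orientation, secured by the 3-alkoxy substituent; acyl transfer ahead of protonation of the aryl anion, favoured by hot dilute THF and excess CsF that keeps free acid out of solution; and 6-endo over 5-exo closure, favoured for a polarised aryl ynone in an aprotic medium. No stereocentre is formed.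

**Step 9**
Reactants: 15 3'-benzyloxy-7-methoxy-5,4'-bis(methoxymethoxy)flavone
Product: 18 3'-benzyloxy-3-hydroxy-7-methoxy-5,4'-bis(methoxymethoxy)flavone, via 3-lithioflavone 16 (not isolated), via dimethyl boronate 17 (not isolated)
Conditions: LiN(iPr)2 (LDA, 2 equiv), THF, −78 °C; B(OMe)3, −78 °C to 0 °C; AcOH, 30% H2O2, 0 °C to rt
Reagents that add atoms: hydrogen peroxide, OO; lithium diisopropylamide, [Li]N(C(C)C)C(C)C (lithium of 16 only); trimethyl borate, COB(OC)OC (boron ester of 17 only)
Why: Vinylic lithiation of flavones at C3 by the amide base at −78 °C is known, and borylation followed by oxidative boron-to-oxygen migration installs the 3-hydroxyl, the base being too weak to metalate the MOM- or benzyl-bearing rings.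

**Step 10**
Reactants: 18 3'-benzyloxy-3-hydroxy-7-methoxy-5,4'-bis(methoxymethoxy)flavone
Product: 19 3'-O-benzylrhamnetin (3'-benzyloxy-3,5,4'-trihydroxy-7-methoxyflavone)
Conditions: 3 M HCl, MeOH, 50 °C
Reagents that add atoms: none
Why: Acid-catalysed transacetalisation in methanol removes both MOM groups (O5 and O4') while the benzyl and methyl ethers are inert, which exposes exactly the three hydroxyls to be sulfated.

**Step 11**
Reactants: 19 3'-O-benzylrhamnetin
Product: 20 tris(triethylammonium) 3'-O-benzylrhamnetin 3,5,4'-tris(sulfate)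
Conditions: SO3·NMe3 (large excess), Et3N (excess), MeCN, 100 °C (microwave); Sephadex LH-20 or C18
Reagents that add atoms: sulfur trioxide–trimethylamine complex, C[N+](C)(C)S(=O)(=O)[O-]; triethylamine, CCN(CC)CC
Why: This is O-sulfation of phenols by an amine–SO3 complex, with excess reagent, added base and heat chosen because O5–H is chelated to the C4 carbonyl and reacts last, these being the conditions known to persulfate 5-hydroxyflavonoids.

**Step 12**
Reactants: 20 tris(triethylammonium) 3'-O-benzylrhamnetin 3,5,4'-tris(sulfate)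
Product: 22 rhamnetin 3,5,4'-tri-O-sulfate, via debenzylated triethylammonium salt 21 (not isolated)
Conditions: H2 (1 atm), 10% Pd/C, MeOH–H2O, rt; filter; Dowex 50W (H+ form), H2O, 0 °C; freeze-dry at once
Reagents that add atoms: none
Why: Catalytic hydrogenolysis of the aryl benzyl ether leaves aryl sulfate salts, the methyl ether and the chromone double bond untouched, as known for benzyl-protected flavonoid sulfates, and cation exchange on a sulfonic acid resin replaces the ammonium ions by protons.

**Compound list**
1 | 5-methoxyresorcinol | COc1cc(O)cc(O)c1 | starting material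
2 | 2-iodo-5-methoxybenzene-1,3-diol | COc1cc(O)c(I)c(O)c1 | intermediate
3 | 2-iodo-5-methoxy-3-(methoxymethoxy)phenol | COCOc1cc(OC)cc(O)c1I | intermediate
4 | [2-iodo-5-methoxy-3-(methoxymethoxy)phenoxy]trimethylsilane | COCOc1cc(OC)cc(O[Si](C)(C)C)c1I | intermediate
5 | lithium 5-methoxy-3-(methoxymethoxy)-2-(trimethylsilyl)phenoxide | COCOc1cc(OC)cc([O-])c1[Si](C)(C)C.[Li+] | intermediate
6 | 5-methoxy-3-(methoxymethoxy)-2-(trimethylsilyl)phenyl trifluoromethanesulfonate | COCOc1cc(OC)cc(OS(=O)(=O)C(F)(F)F)c1[Si](C)(C)C | intermediate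
7 | 3,4-dihydroxybenzaldehyde | O=Cc1ccc(O)c(O)c1 | starting material
8 | 3-hydroxy-4-(methoxymethoxy)benzaldehyde | O=Cc1ccc(OCOC)c(O)c1 | intermediate
9 | 3-(benzyloxy)-4-(methoxymethoxy)benzaldehyde | O=Cc1ccc(OCOC)c(OCc2ccccc2)c1 | intermediate
10 | 2-(benzyloxy)-4-(2,2-dibromoethenyl)-1-(methoxymethoxy)benzene | BrC(Br)=Cc1ccc(OCOC)c(OCc2ccccc2)c1 | intermediate
11 | lithium [3-(benzyloxy)-4-(methoxymethoxy)phenyl]acetylide | [Li]C#Cc1ccc(OCOC)c(OCc2ccccc2)c1 | intermediate
12 | 3-[3-(benzyloxy)-4-(methoxymethoxy)phenyl]prop-2-ynoic acid | OC(=O)C#Cc1ccc(OCOC)c(OCc2ccccc2)c1 | intermediate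
13 | 5-methoxy-3-(methoxymethoxy)benzyne | COCOC1=CC(OC)=CC#C1 | intermediate
14 | 3-[3-(benzyloxy)-4-(methoxymethoxy)phenyl]-1-[2-hydroxy-4-methoxy-6-(methoxymethoxy)phenyl]prop-2-yn-1-one (present as its caesium phenoxide) | COCOc1cc(OC)cc(O)c1C(=O)C#Cc1ccc(OCOC)c(OCc2ccccc2)c1 | intermediate
15 | 3'-benzyloxy-7-methoxy-5,4'-bis(methoxymethoxy)flavone | COCOc1cc(OC)cc2oc(-c3ccc(OCOC)c(OCc4ccccc4)c3)cc(=O)c12 | intermediate
16 | 3-lithio-3'-benzyloxy-7-methoxy-5,4'-bis(methoxymethoxy)flavone | COCOc1cc(OC)cc2oc(-c3ccc(OCOC)c(OCc4ccccc4)c3)c([Li])c(=O)c12 | intermediate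
17 | dimethyl [3'-benzyloxy-7-methoxy-5,4'-bis(methoxymethoxy)flavon-3-yl]boronate | COCOc1cc(OC)cc2oc(-c3ccc(OCOC)c(OCc4ccccc4)c3)c(B(OC)OC)c(=O)c12 | intermediate
18 | 3'-benzyloxy-3-hydroxy-7-methoxy-5,4'-bis(methoxymethoxy)flavone | COCOc1cc(OC)cc2oc(-c3ccc(OCOC)c(OCc4ccccc4)c3)c(O)c(=O)c12 | intermediate
19 | 3'-O-benzylrhamnetin | COc1cc(O)c2c(=O)c(O)c(-c3ccc(O)c(OCc4ccccc4)c3)oc2c1 | intermediate
20 | tris(triethylammonium) 3'-O-benzylrhamnetin 3,5,4'-tris(sulfate) | COc1cc(OS(=O)(=O)[O-])c2c(=O)c(OS(=O)(=O)[O-])c(-c3ccc(OS(=O)(=O)[O-])c(OCc4ccccc4)c3)oc2c1.CC[NH+](CC)CC.CC[NH+](CC)CC.CC[NH+](CC)CC | intermediate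
21 | tris(triethylammonium) rhamnetin 3,5,4'-tris(sulfate) | COc1cc(OS(=O)(=O)[O-])c2c(=O)c(OS(=O)(=O)[O-])c(-c3ccc(OS(=O)(=O)[O-])c(O)c3)oc2c1.CC[NH+](CC)CC.CC[NH+](CC)CC.CC[NH+](CC)CC | intermediate
22 | rhamnetin 3,5,4'-tri-O-sulfate | COc1cc(OS(=O)(=O)O)c2c(=O)c(OS(=O)(=O)O)c(-c3ccc(OS(=O)(=O)O)c(O)c3)oc2c1 | target

**Total step count:** 12
**Longest linear sequence:** 9 steps (steps 4–12, from 7)

**Steps most likely to fail**

1. Step 8.
   - What may go wrong: the aryl anion at C4a may be protonated before it reaches the ester carbonyl, which stops the cascade at simple O-arylation. The caesium propiolate may also lose CO2 at 125 °C.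
   - Fallback: it sets out from 10 and 3 and comes back at 15. Treatment of 10 with n-BuLi followed by a proton quench should give 2-(benzyloxy)-4-ethynyl-1-(methoxymethoxy)benzene F1. A carbonylative Sonogashira coupling of F1 with iodophenol 3 (PdCl2(PPh3)2, CO, Et2NH, DMF, heat) then places the carbonyl on the carbon that bore iodine, which is C4a, and so gives ynone 14. The secondary amine steers closure of 14 to the six-membered ring of 15.

2. Step 11.
   - What may go wrong: sulfation may stall at the chelated O5–H, and partly sulfated salts are hard to separate.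
   - Fallback: it sets out from 19 and comes back at 22. The three hydroxyls are esterified with the much more electrophilic 2,2,2-trichloroethyl chlorosulfate (Et3N, DMAP, THF). This gives the neutral, silica-stable 3'-O-benzylrhamnetin 3,5,4'-tris(2,2,2-trichloroethyl sulfate) F2, so incompletely reacted material can be separated and resubmitted.
   - Zn and HCO2NH4 in MeOH then fragment the trichloroethyl esters reductively to triammonium 3'-O-benzylrhamnetin 3,5,4'-tris(sulfate) F3.
   - Hydrogenolysis (H2, Pd/C) gives triammonium rhamnetin 3,5,4'-tris(sulfate) F4, and the cold acid resin of step 12 gives 22.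

3. Step 1.
   - What may go wrong: iodine may enter at C4, a second iodination may follow, or traces of acid may move iodine away from the position between the hydroxyls.
   - Fallback: it sets out from 1 and comes back at 5. It places silicon by directed ortho-metalation instead of electrophilic substitution.
   - Mono-alkylation of 1 with MOMCl gives 3-methoxy-5-(methoxymethoxy)phenol F5, and ClC(O)NEt2 with K2CO3 gives 3-methoxy-5-(methoxymethoxy)phenyl diethylcarbamate F6.
   - s-BuLi/TMEDA at −78 °C lithiates the carbon between the two strongest directing groups (carbamate and MOM) rather than those next to the methoxy group. TMSCl then gives 5-methoxy-3-(methoxymethoxy)-2-(trimethylsilyl)phenyl diethylcarbamate F7.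
   - LiAlH4 cleaves the carbamate to 5-methoxy-3-(methoxymethoxy)-2-(trimethylsilyl)phenol F8, and n-BuLi converts F8 into phenoxide 5, which is triflated as in step 3.

**Further compounds**
F1 | step 8 | 2-(benzyloxy)-4-ethynyl-1-(methoxymethoxy)benzene | C#Cc1ccc(OCOC)c(OCc2ccccc2)c1
F2 | step 11 | 3'-O-benzylrhamnetin 3,5,4'-tris(2,2,2-trichloroethyl sulfate) | COc1cc(OS(=O)(=O)OCC(Cl)(Cl)Cl)c2c(=O)c(OS(=O)(=O)OCC(Cl)(Cl)Cl)c(-c3ccc(OS(=O)(=O)OCC(Cl)(Cl)Cl)c(OCc4ccccc4)c3)oc2c1
F3 | step 11 | triammonium 3'-O-benzylrhamnetin 3,5,4'-tris(sulfate) | COc1cc(OS(=O)(=O)[O-])c2c(=O)c(OS(=O)(=O)[O-])c(-c3ccc(OS(=O)(=O)[O-])c(OCc4ccccc4)c3)oc2c1.[NH4+].[NH4+].[NH4+]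
F4 | step 11 | triammonium rhamnetin 3,5,4'-tris(sulfate) | COc1cc(OS(=O)(=O)[O-])c2c(=O)c(OS(=O)(=O)[O-])c(-c3ccc(OS(=O)(=O)[O-])c(O)c3)oc2c1.[NH4+].[NH4+].[NH4+]
F5 | step 1 | 3-methoxy-5-(methoxymethoxy)phenol | COCOc1cc(O)cc(OC)c1
F6 | step 1 | 3-methoxy-5-(methoxymethoxy)phenyl diethylcarbamate | CCN(CC)C(=O)Oc1cc(OC)cc(OCOC)c1
F7 | step 1 | 5-methoxy-3-(methoxymethoxy)-2-(trimethylsilyl)phenyl diethylcarbamate | CCN(CC)C(=O)Oc1cc(OC)cc(OCOC)c1[Si](C)(C)C
F8 | step 1 | 5-methoxy-3-(methoxymethoxy)-2-(trimethylsilyl)phenol | COCOc1cc(OC)cc(O)c1[Si](C)(C)C
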